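**Retrosynthetic overview**
- Last bonds: E-selective cross-metathesis puts on the hydroxy-isopropyl alkene terminus, and a B-alkyl Suzuki coupling joins a vinyl-bearing perhydrobenzoxepine to a cyclohexenyl triflate across the CH2CH2 link.
- Cyclohexene ring: bought as a cyclopentane (2-methylcyclopentane-1,3-dione), allylated and desymmetrised by CBS reduction. It is then enlarged by one carbon with diazoethane (1,2-alkyl shift, loss of N2). This ring expansion brings in the CHMe carbon and leaves a ketone that can enolise only one way, so the tetrasubstituted enol triflate follows.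
- Oxepane and cyclohexane rings: formed in one operation, oxepane first, by an epoxonium cascade of a Shi diepoxide terminated by a silyl dienol ether. MeMgBr/CeCl3 then sets the tertiary carbinol.
- Acyclic diepoxide: the E-trisubstituted alkene comes from Negishi carboalumination/iodination and an alkyl–alkenyl Negishi coupling; the allyl ketone comes from the nitrile.

Assumption: diazoethane (from N-ethyl-N-nitrosourea/KOH), allylzinc bromide, 9-BBN and the D-fructose-derived Shi ketone are bought or made as reagent solutions by standard procedures and are not counted as steps.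

**Route**

Step 1
Reactants: 1 2-methylcyclopentane-1,3-dione; 2 allyl bromide
Product: 3 2-methyl-2-(prop-2-en-1-yl)cyclopentane-1,3-dione
Conditions: NaOH (1 M aq.), rt
Reagents that add atoms: none
Why: C-alkylation of the stabilised 1,3-dione enolate with an allylic halide in water; the new quaternary carbon is still prochiral.

Step 2
Reactants: 3 2-methyl-2-(prop-2-en-1-yl)cyclopentane-1,3-dione
Product: 4 (2R,3R)-3-hydroxy-2-methyl-2-(prop-2-en-1-yl)cyclopentan-1-one
Conditions: (S)-2-methyl-CBS-oxazaborolidine (20 mol%), catecholborane, toluene, −78 °C; aq. work-up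
Reagents that add atoms: none
Why: Corey–Bakshi–Shibata desymmetrising reduction: the catalyst gives the 3R carbinol (quaternary carbon as the large group) and hydride enters anti to the larger allyl group, so OH and allyl are cis (2R,3R); catecholborane does not hydroborate the allyl group.

Step 3
Reactants: 4 (2R,3R)-3-hydroxy-2-methyl-2-(prop-2-en-1-yl)cyclopentan-1-one
Product: 5 (2R,3R)-3-[(tert-butyldimethylsilyl)oxy]-2-methyl-2-(prop-2-en-1-yl)cyclopentan-1-one
Conditions: TBSOTf, 2,6-lutidine, CH2Cl2, −78 → 0 °C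
Reagents that add atoms: tert-butyldimethylsilyl trifluoromethanesulfonate CC(C)(C)[Si](C)(C)OS(=O)(=O)C(F)(F)F
Why: Silyl ether formation; the hydroxyl must be masked against O-alkylation by the diazoalkane and against O-triflation, and no α-hydrogen lies between C=O and C–O, so elimination is impossible.

Step 4
Reactants: 5 (2R,3R)-3-[(tert-butyldimethylsilyl)oxy]-2-methyl-2-(prop-2-en-1-yl)cyclopentan-1-one
Product: 6 (2R,3R)-3-[(tert-butyldimethylsilyl)oxy]-2,6-dimethyl-2-(prop-2-en-1-yl)cyclohexan-1-one (both C6 epimers)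
Conditions: MeCHN2 (2 equiv, toluene solution), Sc(OTf)3 (10 mol%), toluene, −78 → −40 °C
Reagents that add atoms: diazoethane CC=[N+]=[N-]
Why: Lewis-acid-catalysed diazoalkane–ketone ring expansion (Tiffeneau–Demjanov-type 1,2-shift): diazoethane adds to the Sc-activated carbonyl and the less substituted C5 methylene migrates with loss of N2, so CHMe is inserted on the side away from the quaternary carbon; the hindered product resists a second insertion, the two existing stereocentres are untouched and the new C6 centre is erased in step 5.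

Step 5
Reactants: 6 (2R,3R)-3-[(tert-butyldimethylsilyl)oxy]-2,6-dimethyl-2-(prop-2-en-1-yl)cyclohexan-1-one
Product: 8 (5R,6R)-5-[(tert-butyldimethylsilyl)oxy]-2,6-dimethyl-6-(prop-2-en-1-yl)cyclohex-1-en-1-yl trifluoromethanesulfonate, via potassium enolate 7 (not isolated)
Conditions: KN(SiMe3)2, THF, −78 → 0 °C; then PhNTf2, −78 °C → rt
Reagents that add atoms: N-phenylbis(trifluoromethanesulfonimide) O=S(=O)(N(c1ccccc1)S(=O)(=O)C(F)(F)F)C(F)(F)F
Why: Enol triflate formation: only C6 carries an α-hydrogen, so enolisation is regiospecific and O-sulfonylation gives the tetrasubstituted alkenyl triflate.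

Step 6
Reactants: 9 5-bromo-2-methylpent-2-ene
Product: 10 6-methylhept-5-en-1-yne
Conditions: LiC≡CH·H2NCH2CH2NH2, DMSO, 10 °C → rt
Reagents that add atoms: lithium acetylide (ethylenediamine complex) [Li]C#C
Why: SN2 alkynylation of a primary bromide by lithium acetylide.

Step 7
Reactants: 10 6-methylhept-5-en-1-yne
Product: 12 (1E)-1-iodo-2,6-dimethylhepta-1,5-diene, via alkenyldimethylalane 11 (not isolated)
Conditions: Me3Al (2 equiv), Cp2ZrCl2 (25 mol%), CH2Cl2, rt; then I2, THF, −30 → 0 °C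
Reagents that add atoms: trimethylaluminium C[Al](C)C; iodine II
Why: Negishi zirconium-catalysed carboalumination adds Me and Al syn across the terminal alkyne (Me to the internal carbon) and iodinolysis goes with retention, which fixes the E trisubstituted alkene; the trisubstituted prenyl alkene does not react.

Step 8
Reactants: 12 (1E)-1-iodo-2,6-dimethylhepta-1,5-diene; 13 3-iodopropanenitrile
Product: 15 (4E)-5,9-dimethyldeca-4,8-dienenitrile, via 2-cyanoethylzinc iodide 14 (not isolated)
Conditions: 13, Zn dust (activated with Me3SiCl/BrCH2CH2Br), THF, 35 °C; then 12, Pd(PPh3)4 (4 mol%), THF, rt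
Reagents that add atoms: none
Why: Negishi cross-coupling of a functionalised alkylzinc iodide with the alkenyl iodide, with retention of alkene geometry; the nitrile is tolerated.

Step 9
Reactants: 15 (4E)-5,9-dimethyldeca-4,8-dienenitrile
Product: 16 3-[(2R,3R)-3-{2-[(2R)-3,3-dimethyloxiran-2-yl]ethyl}-3-methyloxiran-2-yl]propanenitrile
Conditions: Shi ketone from D-fructose (1,2:4,5-di-O-isopropylidene-β-D-erythro-2,3-hexodiulo-2,6-pyranose, 40 mol%), KHSO5, K2CO3, Bu4NHSO4, MeCN/CH2(OMe)2/aq. Na2B4O7 buffer (pH 10.5), 0 °C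
Reagents that add atoms: potassium peroxymonosulfate [K+].[O-]S(=O)(=O)OO
Why: Shi asymmetric epoxidation (chiral dioxirane, spiro transition state) oxidises both trisubstituted alkenes with the same facial sense, setting the 2R (terminal) and 2R,3R (internal) epoxide centres under catalyst control.

Step 10
Reactants: 16 3-[(2R,3R)-3-{2-[(2R)-3,3-dimethyloxiran-2-yl]ethyl}-3-methyloxiran-2-yl]propanenitrile
Product: 18 1-[(2R,3R)-3-{2-[(2R)-3,3-dimethyloxiran-2-yl]ethyl}-3-methyloxiran-2-yl]hex-5-en-3-one, via zinc ketimine 17 (not isolated)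
Conditions: CH2=CHCH2ZnBr (2 equiv), THF, 0 °C → rt; then cold aq. citric acid (pH 4–5), 0 °C
Reagents that add atoms: allylzinc bromide C=CC[Zn]Br; water O
Why: Single addition of an allylzinc reagent to the nitrile (Blaise-type addition) gives an N-zinc ketimine that mild acid hydrolyses to the β,γ-unsaturated ketone; the trisubstituted epoxides are inert to the soft organozinc.

Step 11
Reactants: 18 1-[(2R,3R)-3-{2-[(2R)-3,3-dimethyloxiran-2-yl]ethyl}-3-methyloxiran-2-yl]hex-5-en-3-one
Product: 20 (3R,5aR,6R,9aR)-3-[(tert-butyldimethylsilyl)oxy]-6-ethenyl-2,2,5a-trimethyloctahydro-1-benzoxepin-7(2H)-one, via silyl dienol ether 19 (not isolated)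
Conditions: TBSOTf (1.2 equiv), Et3N, CH2Cl2, −78 °C; filtration through basic Al2O3 (pentane); then TBSOTf (0.3 equiv), 2,6-di-tert-butyl-4-methylpyridine, CH2Cl2, −78 °C
Reagents that add atoms: tert-butyldimethylsilyl trifluoromethanesulfonate CC(C)(C)[Si](C)(C)OS(=O)(=O)C(F)(F)F
Why: Proposed new method: a silyl-triflate-triggered epoxonium cascade terminated for the first time by the α-carbon of a 1-silyloxy-1,3-diene (made regiospecifically because the CH2 between C=O and vinyl is the most acidic site): TBSOTf silylates the terminal epoxide, the internal epoxide oxygen attacks its tertiary carbon to give a bicyclic epoxonium ion, and C-α of the Z-dienol ether opens that ion with inversion at the methyl-bearing carbon through a chair transition state (vinyl equatorial, trans ring fusion), the ring enlarging to the oxepane as the old epoxide C–O bond breaks, after which silyl loss from the oxocarbenium ion regenerates TBSOTf; γ-attack would need an eight-membered ring holding an E-alkene, so α-attack should win, the epoxide centres of step 9 are relayed into 3R, 5aR and 9aR and the chair sets 6R; the closest known reaction is the silyl-triflate-promoted tandem oxa-/carbacyclisation of diepoxides terminated by simple ketone enol silanes.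

Step 12
Reactants: 20 (3R,5aR,6R,9aR)-3-[(tert-butyldimethylsilyl)oxy]-6-ethenyl-2,2,5a-trimethyloctahydro-1-benzoxepin-7(2H)-one
Product: 21 (3R,5aR,6R,7S,9aR)-3-[(tert-butyldimethylsilyl)oxy]-6-ethenyl-2,2,5a,7-tetramethyldecahydro-1-benzoxepin-7-ol
Conditions: MeMgBr, CeCl3 (anhydrous), THF, −78 °C
Reagents that add atoms: methylmagnesium bromide C[Mg]Br
Why: Organocerium 1,2-addition (Imamoto conditions) suppresses enolisation of the α-vinyl ketone; methyl enters equatorially because the axial face is blocked by the 1,3-diaxial angular methyl, giving the axial 7S hydroxyl cis to the vinyl group.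

Step 13
Reactants: 21 (3R,5aR,6R,7S,9aR)-3-[(tert-butyldimethylsilyl)oxy]-6-ethenyl-2,2,5a,7-tetramethyldecahydro-1-benzoxepin-7-ol; 8 (5R,6R)-5-[(tert-butyldimethylsilyl)oxy]-2,6-dimethyl-6-(prop-2-en-1-yl)cyclohex-1-en-1-yl trifluoromethanesulfonate
Product: 23 (3R,5aR,6R,7S,9aR)-3-[(tert-butyldimethylsilyl)oxy]-6-{2-[(5R,6S)-5-[(tert-butyldimethylsilyl)oxy]-2,6-dimethyl-6-(prop-2-en-1-yl)cyclohex-1-en-1-yl]ethyl}-2,2,5a,7-tetramethyldecahydro-1-benzoxepin-7-ol, via B-alkyl-9-BBN borane 22 (not isolated)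
Conditions: 21, 9-BBN (2.2 equiv), THF, 50 °C; aq. K3PO4 (3 M), rt; then 8, Pd(OAc)2 (10 mol%), SPhos (20 mol%), THF/H2O, 60 °C
Reagents that add atoms: none
Why: B-alkyl Suzuki–Miyaura coupling: anti-Markovnikov hydroboration of the vinyl group, then Pd-catalysed coupling with the enol triflate; aqueous base destroys residual B–H before the allyl-bearing triflate is added, and no stereocentre is touched (the cyclohexene centre changes descriptor from 6R to 6S by CIP priority only).

Step 14
Reactants: 23 the bis-silyl ether from step 13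
Product: 24 (3R,5aR,6R,7S,9aR)-6-{2-[(5R,6S)-5-hydroxy-2,6-dimethyl-6-(prop-2-en-1-yl)cyclohex-1-en-1-yl]ethyl}-2,2,5a,7-tetramethyldecahydro-1-benzoxepine-3,7-diol
Conditions: Bu4NF, THF, 50 °C
Reagents that add atoms: none
Why: Fluoride-driven cleavage of both TBS ethers (desilylation); alkenes and tertiary alcohols are unaffected.

Step 15
Reactants: 24 the triol from step 14; 25 2-methylbut-3-en-2-ol
Product: 26 target
Conditions: second-generation Hoveyda–Grubbs catalyst RuCl2(H2IMes)(=CH-C6H4-2-OiPr) (10 mol%), 25 (10 equiv), CH2Cl2, 40 °C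
Reagents that add atoms: none
Why: Olefin cross-metathesis of the terminal allyl group with an excess of the slowly homodimerising tertiary allylic alcohol gives the E-alkene under thermodynamic control; the tetrasubstituted ring alkene is inert and free hydroxyls are tolerated.

**Compound list**

1 | 2-methylcyclopentane-1,3-dione | CC1C(=O)CCC1=O | starting material
2 | allyl bromide (3-bromoprop-1-ene) | C=CCBr | starting material
3 | 2-methyl-2-(prop-2-en-1-yl)cyclopentane-1,3-dione | C=CCC1(C)C(=O)CCC1=O | intermediate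
4 | (2R,3R)-3-hydroxy-2-methyl-2-(prop-2-en-1-yl)cyclopentan-1-one | O=C1[C@](C)(CC=C)[C@H](O)CC1 | intermediate
5 | (2R,3R)-3-[(tert-butyldimethylsilyl)oxy]-2-methyl-2-(prop-2-en-1-yl)cyclopentan-1-one | O=C1[C@](C)(CC=C)[C@H](O[Si](C)(C)C(C)(C)C)CC1 | intermediate
6 | (2R,3R)-3-[(tert-butyldimethylsilyl)oxy]-2,6-dimethyl-2-(prop-2-en-1-yl)cyclohexan-1-one, C6 epimers | CC1C(=O)[C@](C)(CC=C)[C@H](O[Si](C)(C)C(C)(C)C)CC1 | intermediate
7 | potassium enolate of 6 (not isolated) | CC1=C([O-])[C@](C)(CC=C)[C@H](O[Si](C)(C)C(C)(C)C)CC1.[K+] | intermediate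
8 | (5R,6R)-5-[(tert-butyldimethylsilyl)oxy]-2,6-dimethyl-6-(prop-2-en-1-yl)cyclohex-1-en-1-yl trifluoromethanesulfonate | CC1=C(OS(=O)(=O)C(F)(F)F)[C@](C)(CC=C)[C@H](O[Si](C)(C)C(C)(C)C)CC1 | intermediate
9 | 5-bromo-2-methylpent-2-ene | CC(C)=CCCBr | starting material
10 | 6-methylhept-5-en-1-yne | CC(C)=CCCC#C | intermediate
11 | [(1E)-2,6-dimethylhepta-1,5-dien-1-yl]dimethylalane (not isolated) | CC(C)=CCC/C(C)=C/[Al](C)C | intermediate
12 | (1E)-1-iodo-2,6-dimethylhepta-1,5-diene | CC(C)=CCC/C(C)=C/I | intermediate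
13 | 3-iodopropanenitrile | N#CCCI | starting material
14 | (2-cyanoethyl)zinc iodide (not isolated) | N#CCC[Zn]I | intermediate
15 | (4E)-5,9-dimethyldeca-4,8-dienenitrile | CC(C)=CCC/C(C)=C/CCC#N | intermediate
16 | 3-[(2R,3R)-3-{2-[(2R)-3,3-dimethyloxiran-2-yl]ethyl}-3-methyloxiran-2-yl]propanenitrile | N#CCC[C@H]1O[C@]1(C)CC[C@H]2OC2(C)C | intermediate
17 | N-(bromozincio) ketimine of ketone 18, C=N–ZnBr in place of C=O (not isolated) | C=CCC(=N[Zn]Br)CC[C@H]1O[C@]1(C)CC[C@H]2OC2(C)C | intermediate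
18 | 1-[(2R,3R)-3-{2-[(2R)-3,3-dimethyloxiran-2-yl]ethyl}-3-methyloxiran-2-yl]hex-5-en-3-one | C=CCC(=O)CC[C@H]1O[C@]1(C)CC[C@H]2OC2(C)C | intermediate
19 | tert-butyl{[(3Z)-1-[(2R,3R)-3-{2-[(2R)-3,3-dimethyloxiran-2-yl]ethyl}-3-methyloxiran-2-yl]hexa-3,5-dien-3-yl]oxy}dimethylsilane (not isolated) | C=C/C=C(\O[Si](C)(C)C(C)(C)C)CC[C@H]1O[C@]1(C)CC[C@H]2OC2(C)C | intermediate
20 | (3R,5aR,6R,9aR)-3-[(tert-butyldimethylsilyl)oxy]-6-ethenyl-2,2,5a-trimethyloctahydro-1-benzoxepin-7(2H)-one (trans-fused, vinyl equatorial) | C=C[C@@H]1[C@@]2(C)CC[C@@H](O[Si](C)(C)C(C)(C)C)C(C)(C)O[C@@H]2CCC1=O | intermediate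
21 | (3R,5aR,6R,7S,9aR)-3-[(tert-butyldimethylsilyl)oxy]-6-ethenyl-2,2,5a,7-tetramethyldecahydro-1-benzoxepin-7-ol | C=C[C@@H]1[C@@]2(C)CC[C@@H](O[Si](C)(C)C(C)(C)C)C(C)(C)O[C@@H]2CC[C@]1(C)O | intermediate
22 | 9-{2-[(3R,5aR,6R,7S,9aR)-3-[(tert-butyldimethylsilyl)oxy]-7-hydroxy-2,2,5a,7-tetramethyldecahydro-1-benzoxepin-6-yl]ethyl}-9-borabicyclo[3.3.1]nonane (not isolated) | C1CCC2CCCC1B2CC[C@@H]1[C@@]3(C)CC[C@@H](O[Si](C)(C)C(C)(C)C)C(C)(C)O[C@@H]3CC[C@]1(C)O | intermediate
23 | (3R,5aR,6R,7S,9aR)-3-[(tert-butyldimethylsilyl)oxy]-6-{2-[(5R,6S)-5-[(tert-butyldimethylsilyl)oxy]-2,6-dimethyl-6-(prop-2-en-1-yl)cyclohex-1-en-1-yl]ethyl}-2,2,5a,7-tetramethyldecahydro-1-benzoxepin-7-ol | CC1=C(CC[C@@H]2[C@@]3(C)CC[C@@H](O[Si](C)(C)C(C)(C)C)C(C)(C)O[C@@H]3CC[C@]2(C)O)[C@](C)(CC=C)[C@H](O[Si](C)(C)C(C)(C)C)CC1 | intermediate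
24 | (3R,5aR,6R,7S,9aR)-6-{2-[(5R,6S)-5-hydroxy-2,6-dimethyl-6-(prop-2-en-1-yl)cyclohex-1-en-1-yl]ethyl}-2,2,5a,7-tetramethyldecahydro-1-benzoxepine-3,7-diol | CC1=C(CC[C@@H]2[C@@]3(C)CC[C@@H](O)C(C)(C)O[C@@H]3CC[C@]2(C)O)[C@](C)(CC=C)[C@H](O)CC1 | intermediate
25 | 2-methylbut-3-en-2-ol | C=CC(C)(C)O | starting material
26 | (3R,5aR,6R,7S,9aR)-6-{2-[(5R,6S)-5-hydroxy-6-[(2E)-4-hydroxy-4-methylpent-2-en-1-yl]-2,6-dimethylcyclohex-1-en-1-yl]ethyl}-2,2,5a,7-tetramethyldecahydro-1-benzoxepine-3,7-diol | CC1=C(CC[C@@H]2[C@@]3(C)CC[C@@H](O)C(C)(C)O[C@@H]3CC[C@]2(C)O)[C@](C)(C/C=C/C(C)(C)O)[C@H](O)CC1 | target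

**Step count**
Total: 15 steps. Longest linear sequence: 10 steps (9 → 26, steps 6 to 15); the cyclohexenyl triflate 8 is made in 5 steps (steps 1 to 5) and enters at step 13.

**Three steps most likely to fail, with fallbacks**

1. Step 11, the proposed new dienol-ether-terminated cascade. The risks are γ-reactivity or proton loss to a conjugated silyloxydiene, and isomerisation of the α-vinyl ketone into conjugation. The fallback uses only known chemistry, sets out from diepoxy nitrile 16 and comes back at ketone 20. MeMgBr adds once to the nitrile to give the bromomagnesium ketiminate F1, which mild aqueous acid turns into the diepoxy methyl ketone F2. Kinetic silylation (LiN(iPr)2, TBSCl, THF, −78 °C) gives the terminal TBS enol ether F3. The known enol-silane-terminated tandem oxa-/carbacyclisation (TBSOTf, 2,6-di-tert-butyl-4-methylpyridine, CH2Cl2, −78 °C) gives the bicyclic ketone F4, which has CH2 at C6. Because C5a is quaternary, dehydrogenation with 2-iodoxybenzoic acid can only give the 8,9-enone F5. Kinetic deprotonation of that enone is then forced to C6, and Pd-catalysed α-alkenylation (LiN(SiMe3)2, vinyl bromide, Pd2(dba)3, P(t-Bu)3, THF) gives the 6-vinyl enone F6, as the equatorial 6R isomer directly or after equilibration. Conjugate reduction with [(Ph3P)CuH]6 spares the vinyl group and returns 20.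

2. Step 13, the B-alkyl Suzuki coupling at a tetrasubstituted triflate flanked by a quaternary carbon, where transmetallation or oxidative addition may be slow. The fallback sets out from alcohol 21 and comes back at 23. Hydroboration–oxidation (9-BBN, through borane 22, then NaBO3·4H2O) gives the primary alcohol F7. I2/PPh3/imidazole converts only the primary hydroxyl into the iodide F8. A nickel-catalysed reductive cross-electrophile coupling of F8 with triflate 8 (NiBr2·MeOCH2CH2OMe, 4,4′-di-tert-butyl-2,2′-bipyridine, Zn, DMA, 40 °C) then joins the fragments by a radical-type alkyl transfer that tolerates the free tertiary alcohol and gives 23.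

3. Step 4, the diazoethane ring expansion, where the risks are the regiochemistry of migration, epoxide formation and handling of diazoethane. The fallback sets out from cyclopentanone 5 and comes back at 6. Me3SiCHN2 with BF3·OEt2 (CH2Cl2, −78 °C) inserts CH(SiMe3) by migration of the same C5 methylene and gives the α-silyl ketone F9. K2CO3/MeOH removes silicon and gives the ring-expanded ketone F10. LiN(iPr)2 then MeI (THF, −78 °C) methylates the only enolisable position and gives 6.

**Further compounds**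

F1 | step 11 | N-(bromomagnesio) ketimine formed from nitrile 16 and MeMgBr | CC(=N[Mg]Br)CC[C@H]1O[C@]1(C)CC[C@H]2OC2(C)C
F2 | step 11 | 4-[(2R,3R)-3-{2-[(2R)-3,3-dimethyloxiran-2-yl]ethyl}-3-methyloxiran-2-yl]butan-2-one | CC(=O)CC[C@H]1O[C@]1(C)CC[C@H]2OC2(C)C
F3 | step 11 | tert-butyl({4-[(2R,3R)-3-{2-[(2R)-3,3-dimethyloxiran-2-yl]ethyl}-3-methyloxiran-2-yl]but-1-en-2-yl}oxy)dimethylsilane | C=C(O[Si](C)(C)C(C)(C)C)CC[C@H]1O[C@]1(C)CC[C@H]2OC2(C)C
F4 | step 11 | (3R,5aR,9aR)-3-[(tert-butyldimethylsilyl)oxy]-2,2,5a-trimethyloctahydro-1-benzoxepin-7(2H)-one | C1[C@@]2(C)CC[C@@H](O[Si](C)(C)C(C)(C)C)C(C)(C)O[C@@H]2CCC1=O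
F5 | step 11 | (3R,5aR,9aR)-3-[(tert-butyldimethylsilyl)oxy]-2,2,5a-trimethyl-3,4,5,5a,6,9a-hexahydro-1-benzoxepin-7(2H)-one (8,9-enone) | C1[C@@]2(C)CC[C@@H](O[Si](C)(C)C(C)(C)C)C(C)(C)O[C@@H]2C=CC1=O
F6 | step 11 | (3R,5aR,6R,9aR)-3-[(tert-butyldimethylsilyl)oxy]-6-ethenyl-2,2,5a-trimethyl-3,4,5,5a,6,9a-hexahydro-1-benzoxepin-7(2H)-one | C=C[C@@H]1[C@@]2(C)CC[C@@H](O[Si](C)(C)C(C)(C)C)C(C)(C)O[C@@H]2C=CC1=O
F7 | step 13 | (3R,5aR,6R,7S,9aR)-3-[(tert-butyldimethylsilyl)oxy]-6-(2-hydroxyethyl)-2,2,5a,7-tetramethyldecahydro-1-benzoxepin-7-ol | OCC[C@@H]1[C@@]2(C)CC[C@@H](O[Si](C)(C)C(C)(C)C)C(C)(C)O[C@@H]2CC[C@]1(C)O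
F8 | step 13 | (3R,5aR,6R,7S,9aR)-3-[(tert-butyldimethylsilyl)oxy]-6-(2-iodoethyl)-2,2,5a,7-tetramethyldecahydro-1-benzoxepin-7-ol | ICC[C@@H]1[C@@]2(C)CC[C@@H](O[Si](C)(C)C(C)(C)C)C(C)(C)O[C@@H]2CC[C@]1(C)O
F9 | step 4 | (2R,3R)-3-[(tert-butyldimethylsilyl)oxy]-2-methyl-2-(prop-2-en-1-yl)-6-(trimethylsilyl)cyclohexan-1-one, C6 epimers | C[Si](C)(C)C1C(=O)[C@](C)(CC=C)[C@H](O[Si](C)(C)C(C)(C)C)CC1
F10 | step 4 | (2R,3R)-3-[(tert-butyldimethylsilyl)oxy]-2-methyl-2-(prop-2-en-1-yl)cyclohexan-1-one | O=C1[C@](C)(CC=C)[C@H](O[Si](C)(C)C(C)(C)C)CCC1
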